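**Plan**
- Retrosynthesis: the C3=C4 double bond is first masked as a C4 phenylsulfonyl chroman; then the C8–prenyl bond, the C8–I bond and the α-diketone (from a deoxybenzoin CH2) are taken back; then C4–C4a and C3–C2 are cut together, releasing phenyl vinyl sulfone and an aryloxy-isobutyric redox-active ester; last come O1–C2 (etherification) and the C6–acyl bond (Friedel–Crafts).
- Forward: rings A and B are joined as a deoxybenzoin, O1 receives the CMe2–CO2R arm, the pyran ring closes onto ring A in a radical (4+2) annulation, then the diketone, the C8 iodide and the prenyl group follow, and loss of sulfinate unmasks the chromene last.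
- Enabling feature: C4a is a ring-A carbon ortho to the ether oxygen O1 (which carries the CMe2 radical centre) and sits between C8a and the chelated C5–OH; the same C5–OH later expels the C4 sulfinate through an o-quinone methide.
- Stereochemistry: the target has no stereocentre; C4 of the sulfone intermediates is racemic and is erased in the last step.

Key step: step 5

Assumption: positions are named by the chromene numbering of the target (O1, C2 to C8a; ring A = C4a to C8a, ring B = the 4-hydroxyphenyl ring), and compounds 10, 11, 12 and 14 are racemic at C4.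

**Step 1**
Reactants: 1 5-methoxyresorcinol; 2 4-hydroxyphenylacetic acid
Product: 3 1-(2,4-dihydroxy-6-methoxyphenyl)-2-(4-hydroxyphenyl)ethan-1-one
Conditions: BF3·OEt2 (neat), 85 °C; then aq. NaOAc
Reagents that add atoms: none
Why: Friedel–Crafts acylation by the BF3-activated arylacetic acid should occur at C4 of 1 (ortho to one hydroxyl and para to the other, as in resorcinol), which places the ketone between OH and OMe; any isomer acylated between the two hydroxyls would be removed by crystallisation.

**Step 2**
Reactants: 3 deoxybenzoin; 4 benzyl 2-bromo-2-methylpropanoate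
Product: 5 benzyl 2-{3-hydroxy-4-[2-(4-hydroxyphenyl)acetyl]-5-methoxyphenoxy}-2-methylpropanoate
Conditions: K2CO3 (1.1 equiv), DMF, 70 °C
Reagents that add atoms: none
Why: Williamson etherification with the tertiary α-bromo ester (fibrate-type alkylation) should take place at the ring-A hydroxyl para to the ketone, the most acidic phenol (vinylogous acid), while the ortho hydroxyl is held in the chelate and the ring-B phenol stays protonated with about one equivalent of base.

**Step 3**
Reactants: 5 benzyl ester
Product: 6 2-{3-hydroxy-4-[2-(4-hydroxyphenyl)acetyl]-5-methoxyphenoxy}-2-methylpropanoic acid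
Conditions: H2 (1 atm), 10% Pd/C, EtOAc, rt
Reagents that add atoms: none
Why: Hydrogenolysis of the benzyl ester should free the acid under neutral conditions; no alkene is present yet and the electron-rich aryl ketone is not reduced at 1 atm.

**Step 4**
Reactants: 6 acid; 7 N-hydroxyphthalimide
Product: 8 1,3-dioxoisoindolin-2-yl 2-{3-hydroxy-4-[2-(4-hydroxyphenyl)acetyl]-5-methoxyphenoxy}-2-methylpropanoate (redox-active ester)
Conditions: DIC (N,N'-diisopropylcarbodiimide), CH2Cl2/THF, 0 °C to rt, no DMAP
Reagents that add atoms: none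
Why: Carbodiimide (Steglich-type) esterification; without DMAP the acidic N-hydroxyphthalimide should capture the O-acylisourea far faster than the chelated or ring-B phenols.

**Step 5**
Reactants: 8 redox-active ester; 9 phenyl vinyl sulfone
Product: 10 1-[5-hydroxy-7-methoxy-2,2-dimethyl-4-(phenylsulfonyl)chroman-6-yl]-2-(4-hydroxyphenyl)ethan-1-one (racemic)
Conditions: fac-Ir(ppy)3 (ppy = 2-phenylpyridinato, 1 mol %), 9 (3 equiv), degassed MeCN, blue LEDs (450 nm), rt
Reagents that add atoms: none
Why: Proposed new method: the photoexcited trivalent iridium complex transfers one electron to the N-acyloxyphthalimide of 8, which loses CO2 and phthalimide anion to give the tertiary α-aryloxy radical; this nucleophilic radical adds to the CH2 terminus of 9 (Giese addition, forming C2–C3), the electrophilic α-sulfonyl radical then attacks C4a of ring A (forming C4–C4a), and the cyclohexadienyl radical is oxidised by the tetravalent iridium complex and deprotonated by phthalimide anion, so the cycle is redox-neutral. The closest known reaction type is the photoredox decarboxylative radical (4+2) annulation of redox-active esters with electron-poor alkenes (Giese addition followed by homolytic aromatic substitution), which has not been shown for closure onto a pentasubstituted phloroglucinol-type ring between two oxygen-bearing carbons. The pyran ring closes by 6-endo attack of the C4 radical on the C4a end of the C8a=C4a bond, helped by the Thorpe–Ingold effect of the gem-dimethyl group. The new stereocentre C4 forms without control (racemic) and is erased in step 9. The step needs closure at C4a and not at C8, the other carbon ortho to the ether oxygen: the O–H···O=C chelate of the C5 hydroxyl fixes double-bond character in C8a=C4a (the bias that also sends Claisen rearrangements of such ethers to this carbon), and the methoxy methyl, pushed away from the acyl group, shields C8. The sulfonyl group makes 9 a fast trap that outruns side reactions of the tertiary radical and afterwards masks the C3=C4 bond during steps 6 to 8.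

**Step 6**
Reactants: 10 sulfonyl chroman deoxybenzoin
Product: 11 1-[5-hydroxy-7-methoxy-2,2-dimethyl-4-(phenylsulfonyl)chroman-6-yl]-2-(4-hydroxyphenyl)ethane-1,2-dione (racemic)
Conditions: SeO2 (2 equiv), 1,4-dioxane/H2O, 90 °C
Reagents that add atoms: selenium dioxide, O=[Se]=O
Why: Riley oxidation of the active methylene of the 2-hydroxydeoxybenzoin should give the 1,2-diketone; the molecule holds no alkene or allylic C–H at this stage, and the C4–H next to the sulfone is not enolisable.

**Step 7**
Reactants: 11 diketone
Product: 12 1-[5-hydroxy-8-iodo-7-methoxy-2,2-dimethyl-4-(phenylsulfonyl)chroman-6-yl]-2-(4-hydroxyphenyl)ethane-1,2-dione (racemic)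
Conditions: NIS (1.05 equiv), DMF, 0 °C, dark
Reagents that add atoms: N-iodosuccinimide, O=C1CCC(=O)N1I
Why: Electrophilic aromatic iodination should go to C8, the only unsubstituted ring-A carbon (flanked by OMe and O1, para to the C5 hydroxyl); ring B is deactivated by its para acyl group, and no alkene competes because C3=C4 is still masked.

**Step 8**
Reactants: 12 aryl iodide; 13 tributyl(3-methylbut-2-en-1-yl)stannane
Product: 14 1-[5-hydroxy-7-methoxy-2,2-dimethyl-8-(3-methylbut-2-en-1-yl)-4-(phenylsulfonyl)chroman-6-yl]-2-(4-hydroxyphenyl)ethane-1,2-dione (racemic)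
Conditions: Pd(PPh3)4 (5 mol %), CuI (10 mol %), DMF, 80 °C
Reagents that add atoms: none
Why: Stille coupling of the aryl iodide with the prenylstannane (CuI-assisted transmetalation) should deliver the linear 3-methylbut-2-enyl group; phenols, diketone and sulfone tolerate the neutral conditions.

**Step 9**
Reactants: 14 prenylated sulfonyl chroman
Product: 16 1-[5-hydroxy-7-methoxy-2,2-dimethyl-8-(3-methylbut-2-en-1-yl)-2H-chromen-6-yl]-2-(4-hydroxyphenyl)ethane-1,2-dione (target), via o-quinone methide 15 (not isolated)
Conditions: DBU (2.5 equiv), MeCN, 40 °C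
Reagents that add atoms: none
Why: DBU deprotonates the C5 hydroxyl and the phenoxide expels benzenesulfinate from the ortho benzylic C4 (1,4-elimination of an o-hydroxybenzyl sulfone) to give the o-quinone methide, which tautomerises by loss of a C3 proton to the 2H-chromene, so the racemic C4 centre disappears.

**Compound list**
1 | 5-methoxyresorcinol (5-methoxybenzene-1,3-diol) | COc1cc(O)cc(O)c1 | starting material
2 | 4-hydroxyphenylacetic acid | OC(=O)Cc1ccc(O)cc1 | starting material
3 | 1-(2,4-dihydroxy-6-methoxyphenyl)-2-(4-hydroxyphenyl)ethan-1-one | COc1cc(O)cc(O)c1C(=O)Cc1ccc(O)cc1 | intermediate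
4 | benzyl 2-bromo-2-methylpropanoate | CC(C)(Br)C(=O)OCc1ccccc1 | starting material
5 | benzyl 2-{3-hydroxy-4-[2-(4-hydroxyphenyl)acetyl]-5-methoxyphenoxy}-2-methylpropanoate | COc1cc(OC(C)(C)C(=O)OCc2ccccc2)cc(O)c1C(=O)Cc1ccc(O)cc1 | intermediate
6 | 2-{3-hydroxy-4-[2-(4-hydroxyphenyl)acetyl]-5-methoxyphenoxy}-2-methylpropanoic acid | COc1cc(OC(C)(C)C(=O)O)cc(O)c1C(=O)Cc1ccc(O)cc1 | intermediate
7 | N-hydroxyphthalimide | O=C1N(O)C(=O)c2ccccc12 | starting material
8 | 1,3-dioxoisoindolin-2-yl 2-{3-hydroxy-4-[2-(4-hydroxyphenyl)acetyl]-5-methoxyphenoxy}-2-methylpropanoate | COc1cc(OC(C)(C)C(=O)ON2C(=O)c3ccccc3C2=O)cc(O)c1C(=O)Cc1ccc(O)cc1 | intermediate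
9 | phenyl vinyl sulfone | C=CS(=O)(=O)c1ccccc1 | starting material
10 | 1-[5-hydroxy-7-methoxy-2,2-dimethyl-4-(phenylsulfonyl)chroman-6-yl]-2-(4-hydroxyphenyl)ethan-1-one, racemic | COc1cc2c(c(O)c1C(=O)Cc1ccc(O)cc1)C(S(=O)(=O)c1ccccc1)CC(C)(C)O2 | intermediate
11 | 1-[5-hydroxy-7-methoxy-2,2-dimethyl-4-(phenylsulfonyl)chroman-6-yl]-2-(4-hydroxyphenyl)ethane-1,2-dione, racemic | COc1cc2c(c(O)c1C(=O)C(=O)c1ccc(O)cc1)C(S(=O)(=O)c1ccccc1)CC(C)(C)O2 | intermediate
12 | 1-[5-hydroxy-8-iodo-7-methoxy-2,2-dimethyl-4-(phenylsulfonyl)chroman-6-yl]-2-(4-hydroxyphenyl)ethane-1,2-dione, racemic | COc1c(I)c2c(c(O)c1C(=O)C(=O)c1ccc(O)cc1)C(S(=O)(=O)c1ccccc1)CC(C)(C)O2 | intermediate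
13 | tributyl(3-methylbut-2-en-1-yl)stannane | CCCC[Sn](CCCC)(CCCC)CC=C(C)C | starting material
14 | 1-[5-hydroxy-7-methoxy-2,2-dimethyl-8-(3-methylbut-2-en-1-yl)-4-(phenylsulfonyl)chroman-6-yl]-2-(4-hydroxyphenyl)ethane-1,2-dione, racemic | COc1c(CC=C(C)C)c2c(c(O)c1C(=O)C(=O)c1ccc(O)cc1)C(S(=O)(=O)c1ccccc1)CC(C)(C)O2 | intermediate
15 | o-quinone methide: 6-[2-(4-hydroxyphenyl)-2-oxoacetyl]-7-methoxy-2,2-dimethyl-8-(3-methylbut-2-en-1-yl)-2,3-dihydro-5H-chromen-5-one with exocyclic C4=C4a | CC1(C)CC=C2C(=O)C(C(=O)C(=O)c3ccc(O)cc3)=C(OC)C(CC=C(C)C)=C2O1 | intermediate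
16 | 1-[5-hydroxy-7-methoxy-2,2-dimethyl-8-(3-methylbut-2-en-1-yl)-2H-chromen-6-yl]-2-(4-hydroxyphenyl)ethane-1,2-dione | COc1c(CC=C(C)C)c2c(c(O)c1C(=O)C(=O)c1ccc(O)cc1)C=CC(C)(C)O2 | target

**Count**
Total steps: 9. Longest linear sequence: 9 steps (from 1 or 2 to 16); 4, 7, 9 and 13 are purchased.

**Steps most likely to fail**

1. Step 5 (proposed new method). The α-sulfonyl radical may close at C8 instead of C4a. The tertiary radical may also be lost before it adds to 9, by dimerisation or by oxidation and capture by phthalimide anion, or the adduct radical may telomerise with 9. Fallback by known chemistry, setting out from 3 and returning at 16: O-alkylation of the para hydroxyl of 3 with 3-chloro-3-methylbut-1-yne (K2CO3, KI, CuI cat., acetone, reflux) would give the aryl 1,1-dimethylpropargyl ether F1. Heating in N,N-diethylaniline at 140 °C (aromatic Claisen rearrangement, 1,5-hydrogen shift, oxa-6π electrocyclisation, directed by the chelate to the same carbon) would give the chromene deoxybenzoin F2. Riley oxidation (SeO2, dioxane/H2O) would give the chromene diketone F3, iodination with NIS at C8 would give the 8-iodochromene diketone F4, and Stille coupling of F4 with 13 would reach 16.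

2. Step 8. Oxidative addition and transmetalation at the doubly ortho-oxygenated iodide may be slow, which would allow protodeiodination. The prenyl group may also be transferred through its γ-carbon (1,1-dimethylallyl isomer), or the allylic stannane may add to the diketone. Fallback setting out from 12 and returning at 14: Stille coupling with allyltributylstannane (no α/γ question) would give the 8-allyl sulfonyl chroman diketone F5. Cross-metathesis of F5 with 2-methylbut-2-ene (second-generation Grubbs catalyst, RuCl2(=CHPh)(H2IMes)(PCy3), CH2Cl2, 40 °C) would turn allyl into prenyl and give 14; the chromene double bond is still masked and cannot take part.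

3. Step 1. Acylation may occur at the carbon between the two hydroxyls (wrong regiochemistry), or a second acylation may follow. Fallback setting out from 2 and returning at 5, with regiochemistry taken from symmetry: acylation of phloroglucinol with 2 (BF3·OEt2, 85 °C) would give the symmetric trihydroxy deoxybenzoin F6. Alkylation of its para hydroxyl with 4 (K2CO3, DMF) would give the symmetric dihydroxy ester F7. One O-methylation of F7 (MeI 1 equiv, K2CO3 1 equiv, acetone) at one of the two equivalent ortho hydroxyls would give 5, since the remaining hydroxyl is then locked in the chelate.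

**Further compounds**
F1 | step 5 | 1-{2-hydroxy-6-methoxy-4-[(2-methylbut-3-yn-2-yl)oxy]phenyl}-2-(4-hydroxyphenyl)ethan-1-one | COc1cc(OC(C)(C)C#C)cc(O)c1C(=O)Cc1ccc(O)cc1
F2 | step 5 | 1-(5-hydroxy-7-methoxy-2,2-dimethyl-2H-chromen-6-yl)-2-(4-hydroxyphenyl)ethan-1-one | COc1cc2c(c(O)c1C(=O)Cc1ccc(O)cc1)C=CC(C)(C)O2
F3 | step 5 | 1-(5-hydroxy-7-methoxy-2,2-dimethyl-2H-chromen-6-yl)-2-(4-hydroxyphenyl)ethane-1,2-dione | COc1cc2c(c(O)c1C(=O)C(=O)c1ccc(O)cc1)C=CC(C)(C)O2
F4 | step 5 | 1-(5-hydroxy-8-iodo-7-methoxy-2,2-dimethyl-2H-chromen-6-yl)-2-(4-hydroxyphenyl)ethane-1,2-dione | COc1c(I)c2c(c(O)c1C(=O)C(=O)c1ccc(O)cc1)C=CC(C)(C)O2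
F5 | step 8 | 1-[8-allyl-5-hydroxy-7-methoxy-2,2-dimethyl-4-(phenylsulfonyl)chroman-6-yl]-2-(4-hydroxyphenyl)ethane-1,2-dione, racemic | COc1c(CC=C)c2c(c(O)c1C(=O)C(=O)c1ccc(O)cc1)C(S(=O)(=O)c1ccccc1)CC(C)(C)O2
F6 | step 1 | 2-(4-hydroxyphenyl)-1-(2,4,6-trihydroxyphenyl)ethan-1-one | Oc1cc(O)c(C(=O)Cc2ccc(O)cc2)c(O)c1
F7 | step 1 | benzyl 2-{3,5-dihydroxy-4-[2-(4-hydroxyphenyl)acetyl]phenoxy}-2-methylpropanoate | CC(C)(Oc1cc(O)c(C(=O)Cc2ccc(O)cc2)c(O)c1)C(=O)OCc1ccccc1
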